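The route rests on disconnecting the cyclohexene ring C2–C3–C4–C5–C13–C12, which is cis-fused to the cyclobutane along C2–C12, shares C12–C13 with the cyclopentane and carries oxygen at C5. It is cut into a strained cyclobutenone C2=C12 π bond and a C3=C4–C5(OSi)=C13 diene, tied together through C9–C10–C11. One intramolecular Diels–Alder reaction forms C2–C3 and C12–C13, closes that cyclohexene and the cyclopentane, and sets C2, C12 and C13. It leaves a C4=C5 enol ether that later becomes the C3=C4 alkene and the C5 carbinol. The precursor is a (4S)-4-substituted cyclobut-2-enone whose side chain holds the (S)-C9 centre, a silyl-protected CH2O group (C8) and a (Z)-2-silyloxy-1,3-diene.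

Key step: step 10

Remarks on the chemistry (numbering and assumptions):
- Ring carbons keep the target numbers C1–C13 (SMILES order: C1 bears octyl, C5 the tertiary OH, C6 the acid, C8 the secondary OH) in all intermediates; C8 is the CH2O carbon on C9 until the last ring is closed.
- The enantiomer of the pyrrolidine auxiliary that gives (S)-C11 (side chain anti to the proximal methyl group in the cyclobuteniminium ion) is chosen by trial.
- (R,R)-ProPhenol is assumed to give the (S)-carbinol with aliphatic aldehydes, by analogy with its known alkynylations; the ligand antipode is used if a model aldehyde shows the opposite sense.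

Step 1
Reactants: 1 glutaric anhydride; 2 trans-2,5-dimethylpyrrolidine, its enantiomer chosen for (S)-C11 in step 8
Product: 3 5-(trans-2,5-dimethylpyrrolidin-1-yl)-5-oxopentanoic acid
Conditions: DMAP (5 mol %), CH2Cl2, 0 °C → rt
Reagents that add atoms: none
Why: Ring-opening aminolysis of the cyclic anhydride should give the mono-amide acid directly and installs the chiral keteniminium auxiliary before any enone exists, so no amine meets a Michael acceptor later.

Step 2
Reactants: 3 5-(trans-2,5-dimethylpyrrolidin-1-yl)-5-oxopentanoic acid; 4 (R)-4-benzyloxazolidin-2-one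
Product: 6 (R)-4-benzyl-3-[5-(trans-2,5-dimethylpyrrolidin-1-yl)-5-oxopentanoyl]oxazolidin-2-one, via mixed pivalic anhydride 5 (not isolated)
Conditions: PivCl, Et3N, THF, −20 °C; then 4, LiCl, rt
Reagents that add atoms: none
Why: Mixed-anhydride N-acylation of the oxazolidinone (LiCl/Et3N protocol) should acylate only through the activated carboxyl group, the tertiary amide being inert.

Step 3
Reactants: 6 (R)-4-benzyl-3-[5-(trans-2,5-dimethylpyrrolidin-1-yl)-5-oxopentanoyl]oxazolidin-2-one; 7 tert-butyl bromoacetate
Product: 8 tert-butyl (S)-3-[(R)-4-benzyl-2-oxooxazolidine-3-carbonyl]-6-(trans-2,5-dimethylpyrrolidin-1-yl)-6-oxohexanoate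
Conditions: NaHMDS, THF, −78 °C; then 7, −78 → −40 °C
Reagents that add atoms: none
Why: Evans alkylation: only the imide α-CH2 is enolised at −78 °C, and the chelated (Z)-sodium enolate should be alkylated on the face away from the benzyl group, which sets C9 as S.

Step 4
Reactants: 8 tert-butyl (S)-3-[(R)-4-benzyl-2-oxooxazolidine-3-carbonyl]-6-(trans-2,5-dimethylpyrrolidin-1-yl)-6-oxohexanoate
Product: 10 (S)-4-[3-(trans-2,5-dimethylpyrrolidin-1-yl)-3-oxopropyl]dihydrofuran-2(3H)-one, via hydroxy tert-butyl ester 9 (not isolated)
Conditions: LiBH4, H2O (1 equiv), Et2O, 0 °C; then TsOH·H2O (10 mol %), toluene, 60 °C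
Reagents that add atoms: none
Why: Reductive cleavage of the imide with LiBH4 should give the C8 alcohol while tert-butyl ester and tertiary amide survive, and acid-catalysed lactonisation then expels tert-butanol to give the γ-lactone.

Step 5
Reactants: 10 (S)-4-[3-(trans-2,5-dimethylpyrrolidin-1-yl)-3-oxopropyl]dihydrofuran-2(3H)-one
Product: 11 (S)-6-(trans-2,5-dimethylpyrrolidin-1-yl)-3-(hydroxymethyl)-N-methoxy-N-methyl-6-oxohexanamide
Conditions: MeNH(OMe)·HCl, AlMe3, CH2Cl2, 0 °C → rt; Rochelle salt work-up
Reagents that add atoms: N,O-dimethylhydroxylamine hydrochloride, CNOC.Cl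
Why: Weinreb aminolysis of the lactone by the aluminium amide should open the ring at C5, while the hindered pyrrolidine amide does not transamidate.

Step 6
Reactants: 11 (S)-6-(trans-2,5-dimethylpyrrolidin-1-yl)-3-(hydroxymethyl)-N-methoxy-N-methyl-6-oxohexanamide
Product: 12 (S)-3-{[(tert-butyldiphenylsilyl)oxy]methyl}-6-(trans-2,5-dimethylpyrrolidin-1-yl)-N-methoxy-N-methyl-6-oxohexanamide
Conditions: TBDPSCl, imidazole, DMF, 0 °C → rt
Reagents that add atoms: tert-butyl(chloro)diphenylsilane, CC(C)(C)[Si](Cl)(c1ccccc1)c1ccccc1
Why: Silylation of the primary alcohol stops relactonisation and gives an ether that should tolerate the Grignard reagent, Tf2O and aqueous acid, which an electron-rich benzyl ether might not.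

Step 7
Reactants: 12 (S)-3-{[(tert-butyldiphenylsilyl)oxy]methyl}-6-(trans-2,5-dimethylpyrrolidin-1-yl)-N-methoxy-N-methyl-6-oxohexanamide; 13 vinylmagnesium bromide
Product: 14 (S)-4-{[(tert-butyldiphenylsilyl)oxy]methyl}-1-(trans-2,5-dimethylpyrrolidin-1-yl)oct-7-ene-1,6-dione
Conditions: THF, −78 → 0 °C; inverse quench into cold 1 M HCl
Reagents that add atoms: none
Why: Weinreb ketone synthesis: the chelated tetrahedral adduct prevents over-addition, the tertiary amide is inert below 0 °C, and the acidic inverse quench keeps the released methoxyamine from adding to the new enone.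

Step 8
Reactants: 14 (S)-4-{[(tert-butyldiphenylsilyl)oxy]methyl}-1-(trans-2,5-dimethylpyrrolidin-1-yl)oct-7-ene-1,6-dione; 15 acetylene
Product: 18 (S)-4-[(S)-2-{[(tert-butyldiphenylsilyl)oxy]methyl}-4-oxohex-5-en-1-yl]cyclobut-2-en-1-one, via keteniminium triflate 16 (not isolated), via cyclobuteniminium triflate 17 (not isolated)
Conditions: Tf2O, 2,4,6-collidine, ClCH2CH2Cl, −20 °C → rt; C2H2 (1 atm), rt → 40 °C; then H2O, rt, work-up at pH 3
Reagents that add atoms: water, O
Why: Keteniminium–alkyne [2+2] cycloaddition (Ghosez type): Tf2O/collidine turns the amide into the aldoketeniminium ion, acetylene adds to give the cyclobuteniminium salt in which the C10 chain should settle anti to the proximal methyl group of the C2-symmetric auxiliary (C11 = S with the appropriate pyrrolidine enantiomer), the electron-poor enone alkene is no partner for this electrophile, C11 cannot epimerise because enolisation would create a cyclobutadiene, and hydrolysis at acidic pH keeps the released amine protonated.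

Step 9
Reactants: 18 (S)-4-[(S)-2-{[(tert-butyldiphenylsilyl)oxy]methyl}-4-oxohex-5-en-1-yl]cyclobut-2-en-1-one
Product: 19 (S)-4-[(S,Z)-4-[(tert-butyldimethylsilyl)oxy]-2-{[(tert-butyldiphenylsilyl)oxy]methyl}hexa-3,5-dien-1-yl]cyclobut-2-en-1-one
Conditions: TBSOTf, Et3N, CH2Cl2, −78 °C; cold NaHCO3 work-up, used at once
Reagents that add atoms: tert-butyldimethylsilyl triflate, CC(C)(C)[Si](C)(C)OS(=O)(=O)C(F)(F)F
Why: Soft enolisation of the vinyl ketone at its only α'-methylene (C13) should give the cross-conjugated silyl dienol ether with the usual Z preference (C9 trans to the vinyl group, as the cycloaddition needs), while the cyclobutenone is the less basic carbonyl and cannot enolise without antiaromaticity.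

Step 10
Reactants: 19 (S)-4-[(S,Z)-4-[(tert-butyldimethylsilyl)oxy]-2-{[(tert-butyldiphenylsilyl)oxy]methyl}hexa-3,5-dien-1-yl]cyclobut-2-en-1-one
Product: 20 tricyclic cycloadduct (C1 cyclobutanone; C4=C5 TBS enol ether; C9 CH2OTBDPS on the convex face; H2 H11 H12 H13 all cis)
Conditions: toluene (0.01 M), BHT (cat.), 25 → 45 °C
Reagents that add atoms: none
Why: The electron-rich (Z)-2-silyloxydiene (C3=C4–C5(OTBS)=C13) should add suprafacially across the strained C2=C12 bond of the cyclobutenone in a concerted, asynchronous normal-demand [4+2] cycloaddition that forms C12–C13 and C2–C3 and leaves the C4=C5 silyl enol ether. The closest known reaction type is the Diels–Alder reaction of cyclobutenones as strain-activated dienophiles, in its intramolecular type 1 (nonatriene-like) form. The cyclohexene C2–C3–C4–C5–C13–C12 is the cycloadduct ring itself, and the cyclopentane C9–C10–C11–C12–C13 closes as the tether ring, the three-atom tether C11–C10–C9 joining dienophile carbon C12 to diene terminus C13. C2 and C12 are controlled by the preset C11 centre, because the short tether lets the diene reach only the face of the four-membered ring that carries C10 (H2, H11 and H12 cis), and C13 is controlled by the endo transition state with the cyclobutenone under C4–C5, the exo mode being excluded since it would need a trans-fused hydrindene on a cis-fused cyclobutane. The step needs para regiochemistry (C13, the enol ether β-carbon, to C12, the enone β-carbon), which electronics and tether both enforce, and a rate well above that of 4π-electrocyclic opening of the cyclobutenone, which the release of ring strain on rehybridisation should secure at 25–45 °C. The (S)-C9 centre is matched with (S)-C11 and places its CH2OTBDPS group on the convex face of the forming bicycle, so any C11 epimer carried over from step 8 should react more slowly and give a separable diastereomer.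

Step 11
Reactants: 20 tricyclic cycloadduct; 21 (methoxymethyl)triphenylphosphonium chloride
Product: 22 C1 methoxymethylene derivative of 20 (C1=CH–OMe as E/Z mixture; C4=C5 TBS enol ether retained)
Conditions: KHMDS, THF, 0 °C; then 20, 0 °C → rt
Reagents that add atoms: none
Why: Wittig methoxymethylenation: the strained cyclobutanone is a reactive carbonyl partner that does not enolise readily, and both silyl groups should be inert to the ylide.

Step 12
Reactants: 22 C1 methoxymethylene derivative of 20
Product: 24 keto aldehyde (C5 ketone; C1 formyl group on the convex face cis to H2 and H11), via endo aldehyde 23 (not isolated)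
Conditions: 1 M HCl, THF, rt; then DBU (0.2 equiv), CH2Cl2, rt
Reagents that add atoms: water, O
Why: Acid hydrolysis of both enol ethers should give the C5 ketone and the C1 aldehyde (protonated first from the convex face), and base-catalysed epimerisation through the enol then moves the formyl group to the convex face, trans to C3 and C10, so C1 is set under thermodynamic control.

Step 13
Reactants: 24 keto aldehyde; 25 heptyltriphenylphosphonium bromide
Product: 26 C1 (Z)-oct-1-enyl ketone (C5 ketone; C9 CH2OTBDPS)
Conditions: NaHMDS, THF, 0 °C; then 24, −78 → 0 °C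
Reagents that add atoms: none
Why: Wittig olefination with a non-stabilised ylide should be selective for the aldehyde over the hindered C5 ketone at low temperature, and the alkene geometry is of no consequence.

Step 14
Reactants: 26 C1 (Z)-oct-1-enyl ketone
Product: 27 C1 octyl ketone (octyl on the convex face; C5 ketone; C9 CH2OTBDPS)
Conditions: H2 (1 atm), 10% Pd/C, EtOAc, rt
Reagents that add atoms: none
Why: Catalytic hydrogenation saturates the only C=C bond and should leave ketone and silyl ether alone, which completes the exo octyl chain without touching C1.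

Step 15
Reactants: 27 C1 octyl ketone
Product: 29 enone (C3=C4–C5=O; C1 octyl; C9 CH2OTBDPS), via trimethylsilyl enol ether 28 (not isolated)
Conditions: LDA, TMSCl, THF, −78 °C; then Pd(OAc)2, MeCN, rt
Reagents that add atoms: none
Why: Kinetic deprotonation should take the C4 methylene (C13 is a hindered methine shared by three rings), and Saegusa–Ito oxidation of the silyl enol ether (palladium enolate, β-hydride loss from C3) then gives the C3=C4 enone regiospecifically.

Step 16
Reactants: 29 enone silyl ether
Product: 30 enone primary alcohol (C9 CH2OH)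
Conditions: HF·pyridine, pyridine, THF, 0 °C → rt
Reagents that add atoms: none
Why: Fluoride cleavage of the primary silyl ether under buffered, non-basic conditions should neither deconjugate nor attack the enone.

Step 17
Reactants: 30 enone primary alcohol
Product: 31 enone aldehyde (C9 CHO; the formyl carbon is C8)
Conditions: DMP, CH2Cl2, 0 °C → rt
Reagents that add atoms: none
Why: Dess–Martin oxidation gives the aldehyde under neutral conditions, and C9 is not at risk because its epimer would carry the formyl group on the concave face.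

Step 18
Reactants: 31 enone aldehyde; 32 methyl propiolate
Product: 33 methyl 4-hydroxybut-2-ynoate attached through C4 (= C8; S) to C9 of the tricyclic enone
Conditions: Me2Zn, (R,R)-ProPhenol (20 mol %), Ph3P=O (40 mol %), toluene, 4 °C
Reagents that add atoms: none
Why: Zinc–ProPhenol asymmetric alkynylation: the chiral dinuclear zinc catalyst should deliver the zinc propiolate to one aldehyde face and set C8 as S under reagent control (an α-branched aldehyde of this kind offers little and possibly opposing substrate bias), while alkynylzinc species do not add to the hindered enone.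

Step 19
Reactants: 33 γ-hydroxy ynoate
Product: 34 triethylsilyl ether of 33
Conditions: TESOTf, 2,6-lutidine, CH2Cl2, −78 °C
Reagents that add atoms: triethylsilyl triflate, CC[Si](CC)(CC)OS(=O)(=O)C(F)(F)F
Why: Silylation of the propargylic alcohol removes the acidic O–H that would protonate the copper allenolate of the next step, and the hindered base should not add to the ynoate.

Step 20
Reactants: 34 triethylsilyl-protected γ-hydroxy ynoate
Product: 35 tetracyclic methyl ester (C5 tertiary OH cis to H13; C6=C7 enoate; C8 OTES)
Conditions: [(Ph3P)CuH]6 (0.18 equiv), toluene, −40 → −20 °C; aq. NH4Cl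
Reagents that add atoms: none
Why: Proposed new method: hydrocupration of the alkynoate by Stryker's reagent should put hydride on C7 and give a copper allenolate whose C6 adds to the C5 ketone through a six-membered transition state from the face that carries the C9 tether, so the new ring is cis-fused (C5–OH cis to H13) and the endocyclic C6=C7 enoate results because the allenolate has no fixed alkene geometry; the closest known reaction type is the conjugate reduction–aldol cyclisation of alkynones and of enoates onto ketones with the same reagent, and selectivity over the ring enone relies on the faster hydrometallation of the unhindered, ester-activated alkyne at −40 °C with one equivalent of hydride.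

Step 21
Reactants: 35 tetracyclic methyl ester
Product: 37 target acid CNP0106718.3, via triethylsilyl ether acid 36 (not isolated)
Conditions: LiOH·H2O, THF/MeOH/H2O, rt → 40 °C; then AcOH/THF/H2O (3:1:1), rt
Reagents that add atoms: lithium hydroxide, [Li+].[OH-]
Why: Saponification of the methyl ester followed by mild acidic cleavage of the triethylsilyl ether, which the tertiary allylic alcohol should tolerate; the hydroxy acid cannot lactonise because a butenolide would need a bridgehead alkene.

Compound list
1 | glutaric anhydride | O=C1CCCC(=O)O1 | starting material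
2 | trans-2,5-dimethylpyrrolidine (one enantiomer; its stereocentres are left unspecified in the SMILES, here and in every compound that carries it) | CC1CCC(C)N1 | starting material
3 | 5-(trans-2,5-dimethylpyrrolidin-1-yl)-5-oxopentanoic acid | OC(=O)CCCC(=O)N1C(C)CCC1C | intermediate
4 | (R)-4-benzyloxazolidin-2-one | O=C1N[C@H](Cc2ccccc2)CO1 | starting material
5 | mixed pivalic anhydride of 3 (not isolated) | CC(C)(C)C(=O)OC(=O)CCCC(=O)N1C(C)CCC1C | intermediate
6 | (R)-4-benzyl-3-[5-(trans-2,5-dimethylpyrrolidin-1-yl)-5-oxopentanoyl]oxazolidin-2-one | O=C(CCCC(=O)N1C(C)CCC1C)N1[C@H](Cc2ccccc2)COC1=O | intermediate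
7 | tert-butyl bromoacetate | CC(C)(C)OC(=O)CBr | starting material
8 | tert-butyl (S)-3-[(R)-4-benzyl-2-oxooxazolidine-3-carbonyl]-6-(trans-2,5-dimethylpyrrolidin-1-yl)-6-oxohexanoate | O=C([C@H](CC(=O)OC(C)(C)C)CCC(=O)N1C(C)CCC1C)N1[C@H](Cc2ccccc2)COC1=O | intermediate
9 | tert-butyl (S)-6-(trans-2,5-dimethylpyrrolidin-1-yl)-3-(hydroxymethyl)-6-oxohexanoate (not isolated) | OC[C@H](CC(=O)OC(C)(C)C)CCC(=O)N1C(C)CCC1C | intermediate
10 | (S)-4-[3-(trans-2,5-dimethylpyrrolidin-1-yl)-3-oxopropyl]dihydrofuran-2(3H)-one | O=C1C[C@H](CCC(=O)N2C(C)CCC2C)CO1 | intermediate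
11 | (S)-6-(trans-2,5-dimethylpyrrolidin-1-yl)-3-(hydroxymethyl)-N-methoxy-N-methyl-6-oxohexanamide | OC[C@H](CC(=O)N(C)OC)CCC(=O)N1C(C)CCC1C | intermediate
12 | (S)-3-{[(tert-butyldiphenylsilyl)oxy]methyl}-6-(trans-2,5-dimethylpyrrolidin-1-yl)-N-methoxy-N-methyl-6-oxohexanamide | CC(C)(C)[Si](c1ccccc1)(c1ccccc1)OC[C@H](CC(=O)N(C)OC)CCC(=O)N1C(C)CCC1C | intermediate
13 | vinylmagnesium bromide | C=C[Mg]Br | starting material
14 | (S)-4-{[(tert-butyldiphenylsilyl)oxy]methyl}-1-(trans-2,5-dimethylpyrrolidin-1-yl)oct-7-ene-1,6-dione | CC(C)(C)[Si](c1ccccc1)(c1ccccc1)OC[C@H](CC(=O)C=C)CCC(=O)N1C(C)CCC1C | intermediate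
15 | acetylene | C#C | starting material
16 | trans-1-[(S)-4-{[(tert-butyldiphenylsilyl)oxy]methyl}-6-oxoocta-1,7-dien-1-ylidene]-2,5-dimethylpyrrolidin-1-ium triflate (keteniminium salt; not isolated) | CC(C)(C)[Si](c1ccccc1)(c1ccccc1)OC[C@H](CC(=O)C=C)CC=C=[N+]1C(C)CCC1C.[O-]S(=O)(=O)C(F)(F)F | intermediate
17 | trans-1-{(S)-4-[(S)-2-{[(tert-butyldiphenylsilyl)oxy]methyl}-4-oxohex-5-en-1-yl]cyclobut-2-en-1-ylidene}-2,5-dimethylpyrrolidin-1-ium triflate (cyclobuteniminium salt; not isolated) | CC(C)(C)[Si](c1ccccc1)(c1ccccc1)OC[C@H](CC(=O)C=C)C[C@H]1C=CC1=[N+]2C(C)CCC2C.[O-]S(=O)(=O)C(F)(F)F | intermediate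
18 | (S)-4-[(S)-2-{[(tert-butyldiphenylsilyl)oxy]methyl}-4-oxohex-5-en-1-yl]cyclobut-2-en-1-one | CC(C)(C)[Si](c1ccccc1)(c1ccccc1)OC[C@H](CC(=O)C=C)C[C@H]1C=CC1=O | intermediate
19 | (S)-4-[(S,Z)-4-[(tert-butyldimethylsilyl)oxy]-2-{[(tert-butyldiphenylsilyl)oxy]methyl}hexa-3,5-dien-1-yl]cyclobut-2-en-1-one (key-step precursor) | CC(C)(C)[Si](c1ccccc1)(c1ccccc1)OC[C@H](/C=C(\O[Si](C)(C)C(C)(C)C)C=C)C[C@H]1C=CC1=O | intermediate
20 | tricyclic cycloadduct: C1 cyclobutanone cis-fused at C2–C12 to the cyclohexene (C4=C5 TBS enol ether) and at C11–C12 to the cyclopentane; C9 CH2OTBDPS on the convex face (H9 trans to H13); H2 H11 H12 H13 all cis | O=C1[C@@H]2CC=C(O[Si](C)(C)C(C)(C)C)[C@@H]3[C@@H](CO[Si](c4ccccc4)(c4ccccc4)C(C)(C)C)C[C@H]1[C@H]23 | intermediate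
21 | (methoxymethyl)triphenylphosphonium chloride | COC[P+](c1ccccc1)(c1ccccc1)c1ccccc1.[Cl-] | starting material
22 | C1 methoxymethylene derivative of 20 (C1=CH–OMe; E/Z mixture) | COC=C1[C@@H]2CC=C(O[Si](C)(C)C(C)(C)C)[C@@H]3[C@@H](CO[Si](c4ccccc4)(c4ccccc4)C(C)(C)C)C[C@H]1[C@H]23 | intermediate
23 | endo aldehyde: C5 ketone; C1 formyl on the concave face (C1 epimer of 24; not isolated) | O=C[C@@H]1[C@@H]2CCC(=O)[C@@H]3[C@@H](CO[Si](c4ccccc4)(c4ccccc4)C(C)(C)C)C[C@H]1[C@H]23 | intermediate
24 | keto aldehyde: C5 ketone; C1 formyl on the convex face (cis to H2 and H11); C9 CH2OTBDPS | O=C[C@H]1[C@@H]2CCC(=O)[C@@H]3[C@@H](CO[Si](c4ccccc4)(c4ccccc4)C(C)(C)C)C[C@H]1[C@H]23 | intermediate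
25 | heptyltriphenylphosphonium bromide | CCCCCCC[P+](c1ccccc1)(c1ccccc1)c1ccccc1.[Br-] | starting material
26 | C1 (Z)-oct-1-enyl ketone: C5 ketone; C9 CH2OTBDPS | CCCCCC/C=C\[C@H]1[C@@H]2CCC(=O)[C@@H]3[C@@H](CO[Si](c4ccccc4)(c4ccccc4)C(C)(C)C)C[C@H]1[C@H]23 | intermediate
27 | C1 octyl ketone: octyl on the convex face; C5 ketone; C9 CH2OTBDPS | CCCCCCCC[C@H]1[C@@H]2CCC(=O)[C@@H]3[C@@H](CO[Si](c4ccccc4)(c4ccccc4)C(C)(C)C)C[C@H]1[C@H]23 | intermediate
28 | C4=C5 trimethylsilyl enol ether of 27 (not isolated) | CCCCCCCC[C@H]1[C@@H]2CC=C(O[Si](C)(C)C)[C@@H]3[C@@H](CO[Si](c4ccccc4)(c4ccccc4)C(C)(C)C)C[C@H]1[C@H]23 | intermediate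
29 | enone: C3=C4–C5=O; C1 octyl; C9 CH2OTBDPS | CCCCCCCC[C@H]1[C@@H]2C=CC(=O)[C@@H]3[C@@H](CO[Si](c4ccccc4)(c4ccccc4)C(C)(C)C)C[C@H]1[C@H]23 | intermediate
30 | enone primary alcohol: C9 CH2OH | CCCCCCCC[C@H]1[C@@H]2C=CC(=O)[C@@H]3[C@@H](CO)C[C@H]1[C@H]23 | intermediate
31 | enone aldehyde: C9 CHO (C8) | CCCCCCCC[C@H]1[C@@H]2C=CC(=O)[C@@H]3[C@@H](C=O)C[C@H]1[C@H]23 | intermediate
32 | methyl propiolate | C#CC(=O)OC | starting material
33 | γ-hydroxy ynoate: (S)-C8 carbinol on C9; C7≡C6–CO2Me; ring enone unchanged | CCCCCCCC[C@H]1[C@@H]2C=CC(=O)[C@@H]3[C@@H]([C@H](O)C#CC(=O)OC)C[C@H]1[C@H]23 | intermediate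
34 | triethylsilyl ether of 33 | CCCCCCCC[C@H]1[C@@H]2C=CC(=O)[C@@H]3[C@@H]([C@H](O[Si](CC)(CC)CC)C#CC(=O)OC)C[C@H]1[C@H]23 | intermediate
35 | tetracyclic methyl ester: C5 OH cis to H13; C6(CO2Me)=C7; C8 OTES | CCCCCCCC[C@H]1[C@@H]2C=C[C@]3(O)C(C(=O)OC)=C[C@@H](O[Si](CC)(CC)CC)[C@H]4C[C@H]1[C@H]2[C@@H]43 | intermediate
36 | 8-O-triethylsilyl ether of the target acid (not isolated) | CCCCCCCC[C@H]1[C@@H]2C=C[C@]3(O)C(C(=O)O)=C[C@@H](O[Si](CC)(CC)CC)[C@H]4C[C@H]1[C@H]2[C@@H]43 | intermediate
37 | CNP0106718.3 | CCCCCCCC[C@H]1[C@@H]2C=C[C@]3(O)C(C(=O)O)=C[C@@H](O)[C@H]4C[C@H]1[C@H]2[C@@H]43 | target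

Total step count: 21. Longest linear sequence: 21 steps (from glutaric anhydride 1; the route is fully linear).

Steps most likely to fail

1. Step 20 (Proposed new method). What may go wrong: conjugate reduction of the ring enone competing with hydrocupration of the alkynoate, protonation of the allenolate before ring closure, or retro-aldol of the tertiary aldolate. Fallback with known chemistry: setting out from 34, an iodide-triggered halo-aldol cyclisation (MgI2, CH2Cl2, 0 °C; iodide adds to C7 and the β-iodo allenolate closes onto C5) should give the β-iodo tetracyclic ester F1. Palladium-catalysed formate reduction of the vinyl iodide (Pd(PPh3)4, HCO2H, Et3N, DMF, 50 °C) then removes the iodine and comes back to the route at 35.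

2. Step 8. What may go wrong: capture of the keteniminium ion by the tethered ketone oxygen instead of acetylene, sluggish reaction with the weakly nucleophilic alkyne, or weak facial bias at C11. Fallback: setting out from lactone 10, ring opening with Me2AlSEt (AlMe3, EtSH, CH2Cl2) should give the hydroxy thioester F2, which is silylated at once (TBDPSCl, imidazole) to the silyl ether F3. The same Tf2O/collidine, acetylene and water sequence on F3, whose thioester carbonyl is a poor nucleophile, should give the cyclobutenone thioester F4. A neutral palladium/copper-mediated thioester–vinylstannane ketone synthesis (tributyl(vinyl)stannane, Pd2(dba)3, tri(2-furyl)phosphine, copper(I) diphenylphosphinate, THF, rt) then installs the vinyl ketone and comes back to the route at 18.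

3. Step 10. What may go wrong: electrocyclic opening of the cyclobutenone or oligomerisation of the silyloxydiene outrunning the cycloaddition, or formation of the enol ether with the wrong geometry in step 9 so that the diene cannot reach the dienophile. Fallback: setting out from 18, an anionic double Michael closure replaces the thermal cycloaddition. KHMDS (THF, −78 °C) forms the cross-conjugated potassium dienolate of the vinyl ketone, C13 adds to C12, and the resulting cyclobutanone enolate adds through C2 to C3. The final C4=C5 enolate is silylated in the same flask with TBSCl, which comes back to the route at 20; this fallback isolates no new compound (F0).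

Further compounds
F1 | step 20 | β-iodo tetracyclic methyl ester (35 with iodine on C7) | CCCCCCCC[C@H]1[C@@H]2C=C[C@]3(O)C(C(=O)OC)=C(I)[C@@H](O[Si](CC)(CC)CC)[C@H]4C[C@H]1[C@H]2[C@@H]43
F2 | step 8 | S-ethyl (S)-6-(trans-2,5-dimethylpyrrolidin-1-yl)-3-(hydroxymethyl)-6-oxohexanethioate | CCSC(=O)C[C@@H](CO)CCC(=O)N1C(C)CCC1C
F3 | step 8 | S-ethyl (S)-3-{[(tert-butyldiphenylsilyl)oxy]methyl}-6-(trans-2,5-dimethylpyrrolidin-1-yl)-6-oxohexanethioate | CCSC(=O)C[C@@H](CO[Si](c1ccccc1)(c1ccccc1)C(C)(C)C)CCC(=O)N1C(C)CCC1C
F4 | step 8 | S-ethyl (S)-4-[(tert-butyldiphenylsilyl)oxy]-3-{[(S)-4-oxocyclobut-2-en-1-yl]methyl}butanethioate | CCSC(=O)C[C@@H](CO[Si](c1ccccc1)(c1ccccc1)C(C)(C)C)C[C@H]1C=CC1=O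
F0 | step 10 | none | none
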